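A direct plan would alkylate the Evans oxazolidinone imide of the ring A arylacetic acid A1 with a ring B benzyl bromide to set C3, exchange the auxiliary for a methyl ester, add the acrylate by a Heck reaction and unmask two phenols to give the diphenol A2. It would close O1–C2 last, by DDQ oxidation of A2 to the p-quinone methide A3 and addition of the ring A phenol. Its weakest steps would be:
- the oxidative O1–C2 closure, which would have to oxidise one phenol beside a second phenol and a cinnamate, outrun tautomerisation of A3 to a stilbene, and fix C2 only through thermodynamic bias;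
- the homologation of an aryl aldehyde to A1 by methylenation, hydroboration and oxidation, three operations that would add no complexity;
- the attachment and cleavage of a stoichiometric auxiliary, after which an epimerisable α-aryl ester would be carried through several steps.

**New strategy.** The route rests on a one-carbon ring contraction: the dihydrofuran is not closed end to end but cut out of a six-membered pyranone. In an enantioenriched flavanone, ring A shifts from the carbonyl carbon C4 to C3 under a phenyl-λ3-iodane, which forms C3–C3a, expels C4 from the ring as the C3 methyl ester and sets C3 trans to the existing C2 centre in one operation. The feature exploited is that C3 of the target carries ring A and a carboxyl carbon side by side. C2 comes from a catalytic asymmetric aryl addition to a chromone, so no auxiliary, no arylacetic acid homologation and no phenol oxidation to a quinone methide are needed.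

Key step: step 8

Remark on numbering: target atoms are O1, C2, C3, C3a–C7a; ring A is the benzo ring and ring B the catechol ring on C2; flavanone atoms carry the usual chroman-4-one numbers (flavanone C6 and C8 become target C5 and C7).
Remark (assumption): the sense of induction in step 7, (S)-ligand giving the (R)-flavanone, is taken from the behaviour of this catalyst with cyclic enones.

**Route**

Step 1
Reactants: 1 1-(2-hydroxy-3-methoxyphenyl)ethan-1-one
Product: 2 1-(5-bromo-2-hydroxy-3-methoxyphenyl)ethan-1-one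
Conditions: NBS (1.05 equiv), MeCN, 0 °C to rt
Reagents that add atoms: N-bromosuccinimide, O=C1CCC(=O)N1Br
Why: Electrophilic aromatic bromination should go para to the free phenol, the position that is also meta to the acetyl group, as in the bromination of o-vanillin.

Step 2
Reactants: 2 1-(5-bromo-2-hydroxy-3-methoxyphenyl)ethan-1-one
Product: 4 6-bromo-8-methoxy-4H-chromen-4-one, via enaminone 3 (not isolated)
Conditions: Me2NCH(OMe)2 (1.5 equiv), toluene, 100 °C; evaporate; conc. HCl, CH2Cl2, rt
Reagents that add atoms: N,N-dimethylformamide dimethyl acetal, COC(OC)N(C)C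
Why: Condensation of the methyl ketone with the amide acetal gives the β-enaminone, and acid-promoted addition of the phenol with loss of dimethylamine closes the pyranone (enaminone chromone synthesis).

Step 3
Reactants: 4 6-bromo-8-methoxy-4H-chromen-4-one
Product: 5 6-bromo-8-hydroxy-4H-chromen-4-one
Conditions: BBr3 (3 equiv), CH2Cl2, −78 °C to rt; H2O
Reagents that add atoms: none
Why: BBr3 cleavage of the aryl methyl ether should leave the pyranone and the aryl bromide alone, and it is done here so that no Lewis-acid dealkylation is needed once the benzylic C2–O1 bond exists.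

Step 4
Reactants: 5 6-bromo-8-hydroxy-4H-chromen-4-one
Product: 6 6-bromo-8-(triisopropylsilyloxy)-4H-chromen-4-one
Conditions: TIPSCl (1.2 equiv), imidazole, DMF, rt
Reagents that add atoms: triisopropylsilyl chloride, CC(C)[Si](Cl)(C(C)C)C(C)C
Why: Imidazole-mediated silylation of the only hydroxyl group gives an aryl silyl ether that should tolerate the acid of step 8 and fall to fluoride at the end.

Step 5
Reactants: 7 4-bromobenzene-1,2-diol
Product: 8 4-bromo-1,2-bis(triisopropylsilyloxy)benzene
Conditions: TIPSCl (2.5 equiv), imidazole, DMAP (cat.), DMF, 50 °C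
Reagents that add atoms: triisopropylsilyl chloride, CC(C)[Si](Cl)(C(C)C)C(C)C
Why: Double O-silylation of the catechol, with excess reagent, DMAP and warming to drive the second, more hindered silylation.

Step 6
Reactants: 8 4-bromo-1,2-bis(triisopropylsilyloxy)benzene
Product: 11 [3,4-bis(triisopropylsilyloxy)phenyl]boronic acid, via aryllithium 9 (not isolated), via lithium aryltriisopropoxyborate 10 (not isolated)
Conditions: n-BuLi (1.05 equiv), THF, −78 °C; B(OiPr)3, −78 °C to rt; 1 M HCl, 0 °C, brief
Reagents that add atoms: triisopropyl borate, CC(C)OB(OC(C)C)OC(C)C; water, O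
Why: Bromine–lithium exchange, borylation and hydrolysis of the borate; the lithium sits meta and para to the silyloxy groups, so no ortho silyl shift from oxygen to carbon can occur.

Step 7
Reactants: 6 6-bromo-8-(triisopropylsilyloxy)-4H-chromen-4-one; 11 [3,4-bis(triisopropylsilyloxy)phenyl]boronic acid
Product: 12 (2R)-6-bromo-2-[3,4-bis(triisopropylsilyloxy)phenyl]-8-(triisopropylsilyloxy)-2,3-dihydro-4H-chromen-4-one
Conditions: 11 (2 equiv), Pd(OCOCF3)2 (5 mol%), (S)-4-tert-butyl-2-(pyridin-2-yl)-4,5-dihydrooxazole (6 mol%), NH4PF6 (30 mol%), H2O (5 equiv), ClCH2CH2Cl, 60 °C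
Reagents that add atoms: none
Why: Asymmetric conjugate addition of an arylboronic acid to a chromone (Hayashi–Miyaura-type 1,4-addition) with a cationic divalent palladium pyridine-oxazoline catalyst: aryl transfer from boron, insertion of C2=C3 into the Pd–aryl bond on the face left open by the tert-butyl group, and protonolysis of the palladium enolate by water should set C2 as (R), and the cycle does not pass through zerovalent palladium, so the aryl bromide should stay intact.

Step 8
Reactants: 12 (2R)-6-bromo-2-[3,4-bis(triisopropylsilyloxy)phenyl]-8-(triisopropylsilyloxy)-2,3-dihydro-4H-chromen-4-one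
Product: 15 methyl (2R,3R)-5-bromo-2-[3,4-bis(triisopropylsilyloxy)phenyl]-7-(triisopropylsilyloxy)-2,3-dihydro-1-benzofuran-3-carboxylate, via enol ether 13 (not isolated), via trans ketal-iodane 14 (not isolated)
Conditions: PhI(OAc)2 (1.2 equiv), conc. H2SO4 (2 equiv), HC(OMe)3, 0 °C to rt, Ar; aq NaHCO3
Reagents that add atoms: trimethyl orthoformate, COC(OC)OC
Why: Acidic orthoformate converts ketone 12 into enol ether 13, the phenyl-λ3-iodane adds to C3 on the face anti to the C2 aryl group and methanol captures the oxocarbenium ion, so that the trans ketal-iodane 14 forms with its C3–I bond equatorial and antiperiplanar to the C4–C4a bond. Ring A then migrates from C4 to C3 through a phenonium-type transition state as iodobenzene departs, which forms C3–C3a, contracts the six-membered pyranone to the five-membered dihydrofuran (a ring contraction by 1,2-shift, in which the ring is not closed end to end) and turns the expelled C4 into a dimethoxycarbenium ion that loses one methyl group to acetate and becomes the methyl ester. The closest known reaction type is the oxidative 1,2-aryl shift of aryl alkyl ketones with PhI(OAc)2 or Tl(NO3)3 in trimethyl orthoformate (Taylor–McKillop-type rearrangement), which is known on flavanones as a ring contraction to trans-2-aryl-2,3-dihydrobenzofuran-3-carboxylates. C2 is not involved and keeps the (R) configuration from step 7, while C3 is set by the substrate: anti attack of iodine followed by inversion at C3 during the shift places the ester trans to the aryl group, which gives (2R,3R) and is also the more stable arrangement of this enolisable centre. The step needs migration of ring A in preference to migration of ring B (isoflavone) or loss of H2 (flavone), and this is secured by the diequatorial conformer of 14, in which only C4–C4a is anti to iodine, by the O1 oxygen ortho to the migrating carbon, and by the twisted silyl ethers that should make ring B a poorer migrating group and a poorer target for the oxidant than alkoxy groups would. Keeping the ketone masked as enol ether or ketal in anhydrous medium should also close the retro-oxa-Michael path to the chalcone that could racemise C2.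

Step 9
Reactants: 15 methyl (2R,3R)-5-bromo-2-[3,4-bis(triisopropylsilyloxy)phenyl]-7-(triisopropylsilyloxy)-2,3-dihydro-1-benzofuran-3-carboxylate; 16 methyl acrylate
Product: 17 methyl (2R,3R)-2-[3,4-bis(triisopropylsilyloxy)phenyl]-5-[(E)-3-methoxy-3-oxoprop-1-enyl]-7-(triisopropylsilyloxy)-2,3-dihydro-1-benzofuran-3-carboxylate
Conditions: 16 (2 equiv), Pd2(dba)3 (2.5 mol%), [t-Bu3PH]BF4 (10 mol%), Cy2NMe (1.2 equiv), dioxane, rt to 50 °C
Reagents that add atoms: none
Why: Heck–Mizoroki coupling of the unhindered aryl bromide with the acrylate gives the E-cinnamate by syn-insertion and syn-β-hydride elimination, and the bulky trialkylphosphine allows a temperature at which the hindered amine should not enolise the C3 ester.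

Step 10
Reactants: 17 methyl (2R,3R)-2-[3,4-bis(triisopropylsilyloxy)phenyl]-5-[(E)-3-methoxy-3-oxoprop-1-enyl]-7-(triisopropylsilyloxy)-2,3-dihydro-1-benzofuran-3-carboxylate
Product: 18 methyl (2R,3R)-2-(3,4-dihydroxyphenyl)-7-hydroxy-5-[(E)-3-methoxy-3-oxoprop-1-enyl]-2,3-dihydro-1-benzofuran-3-carboxylate
Conditions: TBAF (3.6 equiv), AcOH (3.6 equiv), THF, 0 °C, Ar; pH 5 buffer
Reagents that add atoms: none
Why: Fluoride cleavage of the three aryl silyl ethers, buffered with acetic acid so that no phenoxide builds up that could open the ring through a p-quinone methide or an ester enolate or let the catechol oxidise.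

**Compound list**

1 | 1-(2-hydroxy-3-methoxyphenyl)ethan-1-one | CC(=O)c1cccc(OC)c1O | starting material
2 | 1-(5-bromo-2-hydroxy-3-methoxyphenyl)ethan-1-one | CC(=O)c1cc(Br)cc(OC)c1O | intermediate
3 | (E)-1-(5-bromo-2-hydroxy-3-methoxyphenyl)-3-(dimethylamino)prop-2-en-1-one | CN(C)/C=C/C(=O)c1cc(Br)cc(OC)c1O | intermediate (not isolated)
4 | 6-bromo-8-methoxy-4H-chromen-4-one | COc1cc(Br)cc2c(=O)ccoc12 | intermediate
5 | 6-bromo-8-hydroxy-4H-chromen-4-one | Oc1cc(Br)cc2c(=O)ccoc12 | intermediate
6 | 6-bromo-8-(triisopropylsilyloxy)-4H-chromen-4-one | CC(C)[Si](Oc1cc(Br)cc2c(=O)ccoc12)(C(C)C)C(C)C | intermediate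
7 | 4-bromobenzene-1,2-diol | Oc1ccc(Br)cc1O | starting material
8 | 4-bromo-1,2-bis(triisopropylsilyloxy)benzene | CC(C)[Si](Oc1ccc(Br)cc1O[Si](C(C)C)(C(C)C)C(C)C)(C(C)C)C(C)C | intermediate
9 | [3,4-bis(triisopropylsilyloxy)phenyl]lithium | [Li]c1ccc(O[Si](C(C)C)(C(C)C)C(C)C)c(O[Si](C(C)C)(C(C)C)C(C)C)c1 | intermediate (not isolated)
10 | lithium [3,4-bis(triisopropylsilyloxy)phenyl]tri(propan-2-yloxy)borate | [Li+].CC(C)O[B-](OC(C)C)(OC(C)C)c1ccc(O[Si](C(C)C)(C(C)C)C(C)C)c(O[Si](C(C)C)(C(C)C)C(C)C)c1 | intermediate (not isolated)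
11 | [3,4-bis(triisopropylsilyloxy)phenyl]boronic acid | OB(O)c1ccc(O[Si](C(C)C)(C(C)C)C(C)C)c(O[Si](C(C)C)(C(C)C)C(C)C)c1 | intermediate
12 | (2R)-6-bromo-2-[3,4-bis(triisopropylsilyloxy)phenyl]-8-(triisopropylsilyloxy)-2,3-dihydro-4H-chromen-4-one | O=C1C[C@H](c2ccc(O[Si](C(C)C)(C(C)C)C(C)C)c(O[Si](C(C)C)(C(C)C)C(C)C)c2)Oc2c(O[Si](C(C)C)(C(C)C)C(C)C)cc(Br)cc12 | intermediate (key-step precursor)
13 | (2R)-6-bromo-4-methoxy-2-[3,4-bis(triisopropylsilyloxy)phenyl]-8-(triisopropylsilyloxy)-2H-chromene | COC1=C[C@H](c2ccc(O[Si](C(C)C)(C(C)C)C(C)C)c(O[Si](C(C)C)(C(C)C)C(C)C)c2)Oc2c(O[Si](C(C)C)(C(C)C)C(C)C)cc(Br)cc12 | intermediate (not isolated)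
14 | (2S,3S)-3-[acetoxy(phenyl)-λ3-iodanyl]-6-bromo-4,4-dimethoxy-2-[3,4-bis(triisopropylsilyloxy)phenyl]-8-(triisopropylsilyloxy)chromane (iodine trans to the aryl group; C2 has the spatial arrangement of 12, the descriptor changes because C3 now outranks the aryl group) | COC1(OC)[C@@H](I(OC(C)=O)c2ccccc2)[C@H](c2ccc(O[Si](C(C)C)(C(C)C)C(C)C)c(O[Si](C(C)C)(C(C)C)C(C)C)c2)Oc2c(O[Si](C(C)C)(C(C)C)C(C)C)cc(Br)cc12 | intermediate (not isolated)
15 | methyl (2R,3R)-5-bromo-2-[3,4-bis(triisopropylsilyloxy)phenyl]-7-(triisopropylsilyloxy)-2,3-dihydro-1-benzofuran-3-carboxylate | Brc1cc(O[Si](C(C)C)(C(C)C)C(C)C)c2c(c1)[C@@H](C(=O)OC)[C@H](c1ccc(O[Si](C(C)C)(C(C)C)C(C)C)c(O[Si](C(C)C)(C(C)C)C(C)C)c1)O2 | intermediate (key-step product)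
16 | methyl acrylate | COC(=O)C=C | starting material
17 | methyl (2R,3R)-2-[3,4-bis(triisopropylsilyloxy)phenyl]-5-[(E)-3-methoxy-3-oxoprop-1-enyl]-7-(triisopropylsilyloxy)-2,3-dihydro-1-benzofuran-3-carboxylate | COC(=O)/C=C/c1cc(O[Si](C(C)C)(C(C)C)C(C)C)c2c(c1)[C@@H](C(=O)OC)[C@H](c1ccc(O[Si](C(C)C)(C(C)C)C(C)C)c(O[Si](C(C)C)(C(C)C)C(C)C)c1)O2 | intermediate
18 | methyl (2R,3R)-2-(3,4-dihydroxyphenyl)-7-hydroxy-5-[(E)-3-methoxy-3-oxoprop-1-enyl]-2,3-dihydro-1-benzofuran-3-carboxylate | COC(=O)/C=C/c1cc(O)c2c(c1)[C@@H](C(=O)OC)[C@H](c1ccc(O)c(O)c1)O2 | target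

**Count and risks**

Total step count: 10. Longest linear sequence: 8 steps (steps 1–4 and 7–10); the ring B branch has 2 steps (5 and 6).

Steps most likely to fail:

1. Step 8. What may go wrong: dehydrogenation to the flavone instead of rearrangement, shift of ring B in place of ring A, attack of the iodane on the electron-rich rings, partial silyl loss in the acid, or erosion of the C2 configuration by reversible ring opening. The fallback is a Wolff ring contraction that sets out from 12 and comes back at 15. The lithium enolate of 12 (LiHMDS, THF, −78 °C, where β-elimination of the aryloxide should be slow) would be acylated with CF3CO2CH2CF3 to the (2R)-3-(trifluoroacetyl)flavanone F1. Detrifluoroacetylative diazo transfer (MsN3, Et3N, H2O, MeCN) would give the 3-diazoflavanone F2. Irradiation at 365 nm in MeOH would expel N2 with 1,2-shift of ring A to the ring-contracted ketene F3, which methanol would capture as 15 together with its cis (2R,3S) epimer F4. A catalytic amount of DBU in toluene would then equilibrate F4 to the trans ester 15.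

2. Step 7. What may go wrong: weak facial discrimination or slow insertion with the bulky electron-rich boronic acid, protodeboronation, or aryl–aryl coupling at the bromide if zerovalent palladium builds up. The fallback is a kinetic resolution that sets out from 6 and comes back at 12. Chromone 6 and 11 would be joined without a chiral ligand (Pd(OCOCF3)2, 2,2'-bipyridine, AcOH/THF/H2O, 60 °C) to the racemic flavanone F5. Noyori-type asymmetric transfer hydrogenation (RuCl(p-cymene)[(S,S)-TsDPEN], HCO2H/Et3N, CH2Cl2, rt, stopped near half conversion) should then reduce the (S)-ketone to the cis-(2S,4S)-flavan-4-ol F6 and leave (R)-12 to be separated by chromatography.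

3. Step 10. What may go wrong: ring opening through a p-quinone methide once the 4'-phenoxide forms, enolate-triggered loss of the aryloxide, or air oxidation of the catecholate under fluoride. The fallback moves the silyl cleavage to a stage where the phenoxides are trapped at once, and ends with an acid step; it sets out from 15 and comes back at 18. Treatment of 15 with CsF and Ac2O in DMF at rt should exchange the three silyl ethers for acetates in one pot and give the triacetate bromide F7. The Heck reaction of step 9 with 16 would give the triacetate cinnamate F8. HCl in MeOH (from AcCl) at rt should then remove the aryl acetates by transesterification, which is degenerate for the two methyl esters, and give 18.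

**Further compounds**

F1 | step 8 | (2R)-6-bromo-3-(2,2,2-trifluoroacetyl)-2-[3,4-bis(triisopropylsilyloxy)phenyl]-8-(triisopropylsilyloxy)chroman-4-one (C3 epimers, in equilibrium with the enol) | O=C1C(C(=O)C(F)(F)F)[C@H](c2ccc(O[Si](C(C)C)(C(C)C)C(C)C)c(O[Si](C(C)C)(C(C)C)C(C)C)c2)Oc2c(O[Si](C(C)C)(C(C)C)C(C)C)cc(Br)cc12
F2 | step 8 | (2S)-6-bromo-3-diazo-2-[3,4-bis(triisopropylsilyloxy)phenyl]-8-(triisopropylsilyloxy)chroman-4-one (spatial arrangement at C2 as in 12) | O=C1C(=[N+]=[N-])[C@H](c2ccc(O[Si](C(C)C)(C(C)C)C(C)C)c(O[Si](C(C)C)(C(C)C)C(C)C)c2)Oc2c(O[Si](C(C)C)(C(C)C)C(C)C)cc(Br)cc12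
F3 | step 8 | {5-bromo-2-[3,4-bis(triisopropylsilyloxy)phenyl]-7-(triisopropylsilyloxy)-1-benzofuran-3(2H)-ylidene}methanone (ketene, C2 arrangement as in 12) | O=C=C1c2cc(Br)cc(O[Si](C(C)C)(C(C)C)C(C)C)c2O[C@H]1c1ccc(O[Si](C(C)C)(C(C)C)C(C)C)c(O[Si](C(C)C)(C(C)C)C(C)C)c1
F4 | step 8 | methyl (2R,3S)-5-bromo-2-[3,4-bis(triisopropylsilyloxy)phenyl]-7-(triisopropylsilyloxy)-2,3-dihydro-1-benzofuran-3-carboxylate (cis) | Brc1cc(O[Si](C(C)C)(C(C)C)C(C)C)c2c(c1)[C@H](C(=O)OC)[C@H](c1ccc(O[Si](C(C)C)(C(C)C)C(C)C)c(O[Si](C(C)C)(C(C)C)C(C)C)c1)O2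
F5 | step 7 | racemic 6-bromo-2-[3,4-bis(triisopropylsilyloxy)phenyl]-8-(triisopropylsilyloxy)-2,3-dihydro-4H-chromen-4-one | O=C1CC(c2ccc(O[Si](C(C)C)(C(C)C)C(C)C)c(O[Si](C(C)C)(C(C)C)C(C)C)c2)Oc2c(O[Si](C(C)C)(C(C)C)C(C)C)cc(Br)cc12
F6 | step 7 | (2S,4S)-6-bromo-2-[3,4-bis(triisopropylsilyloxy)phenyl]-8-(triisopropylsilyloxy)chroman-4-ol (cis) | O[C@H]1C[C@@H](c2ccc(O[Si](C(C)C)(C(C)C)C(C)C)c(O[Si](C(C)C)(C(C)C)C(C)C)c2)Oc2c(O[Si](C(C)C)(C(C)C)C(C)C)cc(Br)cc12
F7 | step 10 | methyl (2R,3R)-7-acetoxy-5-bromo-2-(3,4-diacetoxyphenyl)-2,3-dihydro-1-benzofuran-3-carboxylate | Brc1cc(OC(C)=O)c2c(c1)[C@@H](C(=O)OC)[C@H](c1ccc(OC(C)=O)c(OC(C)=O)c1)O2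
F8 | step 10 | methyl (2R,3R)-7-acetoxy-2-(3,4-diacetoxyphenyl)-5-[(E)-3-methoxy-3-oxoprop-1-enyl]-2,3-dihydro-1-benzofuran-3-carboxylate | COC(=O)/C=C/c1cc(OC(C)=O)c2c(c1)[C@@H](C(=O)OC)[C@H](c1ccc(OC(C)=O)c(OC(C)=O)c1)O2
A1 | direct plan | [5-bromo-2-(methoxymethoxy)-3-(triisopropylsilyloxy)phenyl]acetic acid | COCOc1c(CC(=O)O)cc(Br)cc1O[Si](C(C)C)(C(C)C)C(C)C
A2 | direct plan | methyl (2S)-2-{2-hydroxy-5-[(E)-3-methoxy-3-oxoprop-1-enyl]-3-(triisopropylsilyloxy)phenyl}-3-[4-hydroxy-3-(triisopropylsilyloxy)phenyl]propanoate | COC(=O)/C=C/c1cc(O[Si](C(C)C)(C(C)C)C(C)C)c(O)c(c1)[C@@H](C(=O)OC)Cc2ccc(O)c(O[Si](C(C)C)(C(C)C)C(C)C)c2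
A3 | direct plan | methyl (2S)-2-{2-hydroxy-5-[(E)-3-methoxy-3-oxoprop-1-enyl]-3-(triisopropylsilyloxy)phenyl}-3-[4-oxo-3-(triisopropylsilyloxy)cyclohexa-2,5-dien-1-ylidene]propanoate | COC(=O)/C=C/c1cc(O[Si](C(C)C)(C(C)C)C(C)C)c(O)c(c1)[C@@H](C(=O)OC)C=C2C=CC(=O)C(O[Si](C(C)C)(C(C)C)C(C)C)=C2
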